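**Strategy.** Lactone ring B (C1, O2, C3, C4, C4a, C8a) is opened across its two bonds C4a–C4 and O2–C3. The feature exploited is that C4 and C3 are neighbouring carbons that join an aryl carbon (C4a) to the carboxylate oxygen (O2), which is the pattern an ortho-carboxy arylpalladium species delivers across one double bond of a 1,3-diene. One ligand-controlled palladium heteroannulation therefore forms both bonds, closes ring B and sets C3. Its precursors are an ortho-iodo dimethoxybenzoic acid and an (E)-terminal diene that already carries the C6' ketone and the pentyl terminus. Alkene hydrogenation and cleavage of the 8-methyl ether finish the synthesis.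

Key step: step 7

Remarks on the chemistry:
- Atom labels follow isochroman-1-one numbering (C1 carbonyl, O2, C3, C4, C4a, C5–C8, C8a); the side chain is C1'–C11' from C3. Ring A is the benzene ring, ring B the lactone.
- The target is the 3R lactone. The alkenyl lactone 16 has the same spatial arrangement at C3 and is 3S only because the alkenyl carbon outranks C4.
- The sense of induction of the phosphoramidite in step 7 cannot be predicted with confidence. The ligand enantiomer that delivers the 3S alkenyl lactone is fixed in a first run.
- Stoichiometric species that form in the flask and are consumed before isolation are numbered. Species bound to a catalyst, and the potassium salt of acid 4 in step 7, are described in the Why lines only.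
- The diene branch places the olefination before the Grignard addition, so that no base-sensitive 1,5-keto aldehyde and no unprotected hydroxy ketone are handled.

**Step 1**
Reactants: 1 1-iodo-3,5-dimethoxybenzene
Product: 3 2-iodo-4,6-dimethoxybenzaldehyde, via aryl iminium chloride 2 (not isolated)
Conditions: POCl3, DMF, 0 → 90 °C; then H2O
Reagents that add atoms: N,N-dimethylformamide, CN(C)C=O; water, O
Why: Vilsmeier–Haack formylation, in which the chloroiminium electrophile should attack the ring carbon para to one methoxy group and ortho to the other, a less crowded site than the one between the two methoxy groups, and the iminium salt 2 is hydrolysed to the aldehyde on aqueous work-up.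

**Step 2**
Reactants: 3 2-iodo-4,6-dimethoxybenzaldehyde
Product: 4 2-iodo-4,6-dimethoxybenzoic acid
Conditions: NaClO2, NaH2PO4, 2-methyl-2-butene, t-BuOH/H2O, rt
Reagents that add atoms: sodium chlorite, [Na+].[O-]Cl=O
Why: Pinnick oxidation, in which buffered chlorous acid converts the hindered aldehyde into the acid without touching the aryl iodide or the methyl ethers, while 2-methyl-2-butene traps the hypochlorous acid that could otherwise chlorinate the electron-rich ring.

**Step 3**
Reactants: 5 δ-valerolactone
Product: 7 5-hydroxy-N-methoxy-N-methylpentanamide, via aluminium alkoxide 6 (not isolated)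
Conditions: MeNHOMe·HCl, AlMe3, CH2Cl2, 0 °C → rt; then 1 M HCl
Reagents that add atoms: N,O-dimethylhydroxylamine hydrochloride, Cl.CNOC
Why: Weinreb aminolysis of a lactone, in which the aluminium amide made from AlMe3 and the amine hydrochloride opens the lactone at the acyl carbon and the aluminium alkoxide 6 is hydrolysed on work-up.

**Step 4**
Reactants: 7 5-hydroxy-N-methoxy-N-methylpentanamide
Product: 8 N-methoxy-N-methyl-5-oxopentanamide
Conditions: TEMPO (10 mol %), PhI(OAc)2, CH2Cl2, rt
Reagents that add atoms: none
Why: TEMPO/PhI(OAc)2 oxidation through the oxoammonium ion, which should stop at the aldehyde for a primary alcohol in CH2Cl2 and leaves the Weinreb amide untouched.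

**Step 5**
Reactants: 8 N-methoxy-N-methyl-5-oxopentanamide; 9 diethyl allylphosphonate
Product: 12 (E)-N-methoxy-N-methylocta-5,7-dienamide, via lithiated allylphosphonate 10 (not isolated), via β-oxidophosphonate adduct 11 (not isolated)
Conditions: 9, n-BuLi, THF, −78 °C; then 8; then DMPU, −78 °C → rt
Reagents that add atoms: none
Why: Horner–Wadsworth–Emmons-type olefination with an allylic phosphonate, in which carbanion 10 adds through its α-carbon to the aldehyde (far more electrophilic than the Weinreb amide at −78 °C) and adduct 11 loses lithium diethyl phosphate on warming with DMPU to give the terminal diene, expected mainly as the E isomer.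

**Step 6**
Reactants: 12 (E)-N-methoxy-N-methylocta-5,7-dienamide; 13 pentylmagnesium bromide
Product: 15 (E)-trideca-10,12-dien-6-one, via magnesium hemiaminal chelate 14 (not isolated)
Conditions: C5H11MgBr, THF, 0 °C; then aq. NH4Cl
Reagents that add atoms: none
Why: Weinreb ketone synthesis, in which the Grignard reagent adds once to give the stable five-membered magnesium chelate 14, which collapses to the ketone only on quenching, so no tertiary alcohol should form and the diene is not touched.

**Step 7**
Reactants: 4 2-iodo-4,6-dimethoxybenzoic acid; 15 (E)-trideca-10,12-dien-6-one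
Product: 16 (S)-6,8-dimethoxy-3-[(E)-6-oxoundec-1-en-1-yl]isochroman-1-one
Conditions: Pd2(dba)3 (2.5 mol %), (1,1'-binaphthalene-2,2'-diyl) N,N-bis(1-phenylethyl)phosphoramidite (6 mol %; diastereomer with the axis unlike both amine stereocentres, enantiomer chosen for the 3S configuration of 16), K2CO3, DMF, 60 °C
Reagents that add atoms: none
Why: Proposed new method: zerovalent palladium inserts into the C–I bond of the carboxylate of 4, the aryl group and palladium add syn across the terminal alkene of 15 so that the aryl carbon bonds to the CH2 terminus (bond C4a–C4) and a π-allyl complex of divalent palladium spans C3, C1' and C2', and the tethered carboxylate oxygen O2 then displaces palladium at C3, which returns zerovalent palladium. The closest known reaction type is the palladium-catalysed heteroannulation of 1,3-dienes by ortho-iodo phenols and anilines, which has enantioselective forms, together with the capture of such aryl-derived π-allyl complexes by an ortho carboxylate, known without asymmetric induction; the untested element is the pairing of a carboxylate terminus with a chiral ligand. Ring B closes in a 6-exo mode by attack of O2 on the proximal allyl terminus C3, the alternative attack at C2' requiring an eight-membered ring. The configuration at C3 is controlled by the chiral phosphoramidite on palladium, which selects the face of the terminal alkene in the insertion and thereby the face of the π-allyl left open to O2. The step needs aryl transfer to the unsubstituted diene terminus, C–O bond formation at C3 and an E alkene, and these are secured by the unhindered CH2 end, by the six-membered ring preference and by the syn,syn π-allyl that the E diene gives directly. The remote ketone is inert to zerovalent palladium and carbonate, and 15 is used as the pure E isomer because anti-to-syn isomerisation of a Z-derived complex at C2' would exchange the palladium-bound face at C3.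

**Step 8**
Reactants: 16 (S)-6,8-dimethoxy-3-[(E)-6-oxoundec-1-en-1-yl]isochroman-1-one
Product: 17 (R)-6,8-dimethoxy-3-(6-oxoundecyl)isochroman-1-one
Conditions: H2 (1 atm), RhCl(PPh3)3 (5 mol %), toluene/EtOH, rt
Reagents that add atoms: none
Why: Homogeneous rhodium-catalysed hydrogenation of the Wilkinson type, in which RhCl(PPh3)3 should reduce the unhindered disubstituted alkene by syn addition of H2 without reducing the ketone and, unlike palladium on carbon, without cleaving the allylic C3–O2 bond, so the C3 arrangement is carried over unchanged (the descriptor becomes R because C4 now outranks the saturated chain).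

**Step 9**
Reactants: 17 (R)-6,8-dimethoxy-3-(6-oxoundecyl)isochroman-1-one
Product: 19 (R)-8-hydroxy-6-methoxy-3-(6-oxoundecyl)isochroman-1-one, via aryloxydichloroborane 18 (not isolated)
Conditions: BCl3, CH2Cl2, −78 → 0 °C; then H2O
Reagents that add atoms: none
Why: Chelation-controlled Lewis acid ether cleavage, in which BCl3 binds between the C1 carbonyl oxygen and the peri 8-methoxy oxygen and chloride removes that methyl group to give chelate 18, while the 6-methoxy group (which cannot chelate), the lactone, the ketone and the C3 stereocentre should be untouched at low temperature.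

**Compound list**
1 | 1-iodo-3,5-dimethoxybenzene | COc1cc(I)cc(OC)c1 | starting material
2 | N-[(2-iodo-4,6-dimethoxyphenyl)methylidene]-N-methylmethanaminium chloride (aryl iminium chloride, formed in the flask) | C[N+](C)=Cc1c(I)cc(OC)cc1OC.[Cl-] | intermediate
3 | 2-iodo-4,6-dimethoxybenzaldehyde | O=Cc1c(I)cc(OC)cc1OC | intermediate
4 | 2-iodo-4,6-dimethoxybenzoic acid | OC(=O)c1c(I)cc(OC)cc1OC | intermediate
5 | δ-valerolactone (tetrahydro-2H-pyran-2-one) | O=C1CCCCO1 | starting material
6 | chloro(methyl)aluminium 5-[methoxy(methyl)amino]-5-oxopentan-1-olate (aluminium alkoxide, formed in the flask) | CON(C)C(=O)CCCCO[Al](C)Cl | intermediate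
7 | 5-hydroxy-N-methoxy-N-methylpentanamide | CON(C)C(=O)CCCCO | intermediate
8 | N-methoxy-N-methyl-5-oxopentanamide | CON(C)C(=O)CCCC=O | intermediate
9 | diethyl allylphosphonate | C=CCP(=O)(OCC)OCC | starting material
10 | lithiated diethyl allylphosphonate (formed in the flask) | [Li+].C=C[CH-]P(=O)(OCC)OCC | intermediate
11 | lithium 3-(diethoxyphosphoryl)-8-[methoxy(methyl)amino]-8-oxooct-1-en-4-olate (β-oxidophosphonate adduct, diastereomer mixture, formed in the flask) | [Li+].[O-]C(CCCC(=O)N(C)OC)C(C=C)P(=O)(OCC)OCC | intermediate
12 | (E)-N-methoxy-N-methylocta-5,7-dienamide | CON(C)C(=O)CCC/C=C/C=C | intermediate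
13 | pentylmagnesium bromide, C5H11MgBr (commercial solution in diethyl ether) | CCCCC[Mg]Br | starting material
14 | bromomagnesium (E)-6-[methoxy(methyl)amino]trideca-10,12-dien-6-olate (magnesium hemiaminal chelate, formed in the flask) | CCCCCC(O[Mg]Br)(CCC/C=C/C=C)N(C)OC | intermediate
15 | (E)-trideca-10,12-dien-6-one | CCCCCC(=O)CCC/C=C/C=C | intermediate
16 | (S)-6,8-dimethoxy-3-[(E)-6-oxoundec-1-en-1-yl]isochroman-1-one | CCCCCC(=O)CCC/C=C/[C@@H]1Cc2cc(OC)cc(OC)c2C(=O)O1 | intermediate
17 | (R)-6,8-dimethoxy-3-(6-oxoundecyl)isochroman-1-one | CCCCCC(=O)CCCCC[C@@H]1Cc2cc(OC)cc(OC)c2C(=O)O1 | intermediate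
18 | (R)-8-(dichloroboranyloxy)-6-methoxy-3-(6-oxoundecyl)isochroman-1-one (aryloxydichloroborane, formed in the flask) | CCCCCC(=O)CCCCC[C@@H]1Cc2cc(OC)cc(OB(Cl)Cl)c2C(=O)O1 | intermediate
19 | (R)-8-hydroxy-6-methoxy-3-(6-oxoundecyl)isochroman-1-one | CCCCCC(=O)CCCCC[C@@H]1Cc2cc(OC)cc(O)c2C(=O)O1 | target

**Totals**
Total step count: 9 (steps 1–2 to the acid, steps 3–6 to the dienone, steps 7–9 in common).
Longest linear sequence: 7 steps (steps 3–9, from δ-valerolactone 5 to target 19).

**Steps most likely to fail**

1. Step 7 (carries the label). What may go wrong:
- insufficient face selection in the alkene insertion;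
- erosion of enantiopurity if zerovalent palladium re-ionises the allylic C3–O2 bond of the product on prolonged heating;
- β-hydride elimination from the π-allyl complex to an open-chain aryl triene;
- palladium-mediated loss of CO2 from the electron-rich 2,6-disubstituted acid.

Fallback, known chemistry only, with the stereocentre taken from a hydrolytic kinetic resolution instead of the annulation: it sets out from acid 4 and Grignard reagent 13 and rejoins the route at 17, so that step 8 is not needed. Acid 4 is methylated (MeI, K2CO3, DMF) to methyl 2-iodo-4,6-dimethoxybenzoate F1. Commercial oct-7-enoic acid is converted with carbonyldiimidazole and MeNHOMe·HCl into N-methoxy-N-methyloct-7-enamide F2, which with 13 gives tridec-12-en-6-one F3. Ketalisation (ethylene glycol, TsOH, toluene, water removal) gives 2-(hept-6-en-1-yl)-2-pentyl-1,3-dioxolane F4, and buffered mCPBA gives racemic 2-[5-(2-pentyl-1,3-dioxolan-2-yl)pentyl]oxirane F5. Hydrolytic kinetic resolution with the trivalent cobalt complex (R,R)-(salen)Co(OAc) and 0.55 equiv of water should leave (R)-2-[5-(2-pentyl-1,3-dioxolan-2-yl)pentyl]oxirane F6, the other enantiomer being removed as its diol. Iodine–magnesium exchange on F1 (iPrMgCl·LiCl, THF, −40 °C) gives [3,5-dimethoxy-2-(methoxycarbonyl)phenyl]magnesium chloride F7, which with catalytic CuI opens F6 at its CH2 terminus. The magnesium alkoxide then closes onto the neighbouring ester to give (R)-6,8-dimethoxy-3-[5-(2-pentyl-1,3-dioxolan-2-yl)pentyl]isochroman-1-one F8, and 1 M HCl in THF removes the dioxolane to give 17. The stereocentre is never touched after the resolution, because the aryl group attacks the epoxide CH2.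

2. Step 5. What may go wrong:
- incomplete E selectivity in the elimination;
- attack through the γ-carbon of the ambident allyl anion;
- enolisation of the aldehyde by the basic carbanion.

A Z contaminant matters beyond yield, because it would feed the opposite palladium-bound face at C3 in step 7. Minor Z isomer would first be removed on AgNO3-impregnated silica.

Fallback: it sets out from aldehyde 8 and rejoins at 12. Takai iodo-olefination (CHI3, CrCl2, THF, 0 °C), which is selective for aldehydes and for the E alkene, should give (E)-6-iodo-N-methoxy-N-methylhex-5-enamide F9. Suzuki–Miyaura coupling with vinylboronic acid pinacol ester (Pd(PPh3)4, K2CO3, THF/H2O, 60 °C) should then give 12 with retention of the alkene geometry.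

3. Step 8. What may go wrong:
- slow reduction of the trans-disubstituted alkene;
- rhodium-hydride-mediated migration of the double bond toward C3, which would erase the stereocentre;
- cleavage of the allylic C3–O2 bond.

Fallback: it sets out from 16 and rejoins at 17. The reduction is done without a metal by diimide, generated from dipotassium azodicarboxylate and acetic acid in MeOH/CH2Cl2 at 0 °C → rt. Diimide transfers H2 in a concerted syn fashion to the unpolarised alkene, cannot form allyl–metal species and does not reduce the ketone or the lactone.

**Further compounds**
F1 | step 7 | methyl 2-iodo-4,6-dimethoxybenzoate | COC(=O)c1c(I)cc(OC)cc1OC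
F2 | step 7 | N-methoxy-N-methyloct-7-enamide | CON(C)C(=O)CCCCCC=C
F3 | step 7 | tridec-12-en-6-one | CCCCCC(=O)CCCCCC=C
F4 | step 7 | 2-(hept-6-en-1-yl)-2-pentyl-1,3-dioxolane | CCCCCC1(CCCCCC=C)OCCO1
F5 | step 7 | racemic 2-[5-(2-pentyl-1,3-dioxolan-2-yl)pentyl]oxirane | CCCCCC1(CCCCCC2CO2)OCCO1
F6 | step 7 | (R)-2-[5-(2-pentyl-1,3-dioxolan-2-yl)pentyl]oxirane | CCCCCC1(CCCCC[C@@H]2CO2)OCCO1
F7 | step 7 | [3,5-dimethoxy-2-(methoxycarbonyl)phenyl]magnesium chloride | COC(=O)c1c([Mg]Cl)cc(OC)cc1OC
F8 | step 7 | (R)-6,8-dimethoxy-3-[5-(2-pentyl-1,3-dioxolan-2-yl)pentyl]isochroman-1-one | CCCCCC1(CCCCC[C@@H]2Cc3cc(OC)cc(OC)c3C(=O)O2)OCCO1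
F9 | step 5 | (E)-6-iodo-N-methoxy-N-methylhex-5-enamide | CON(C)C(=O)CCC/C=C/I
F0 | step 8 | none | none
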